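**Retrosynthetic overview**
1. 26 ⇒ C4–C5 (sp2–sp3 Negishi union, last step): (5E,7E)-5-iododienone 22 + (4-methoxy-4-oxobutyl)zinc iodide 24. Enabling feature: the C9 carbonyl of the cyclopentenone ring is conjugated through the exocyclic C8=C7 and the C6=C5 double bonds, so C5–I is a doubly vinylogous acyl iodide that takes up Pd(0) far faster than the C10–Cl bond.
2. 22 ⇒ C7=C8 (aldol condensation at the ring CH2, C8): 2-chloroenone 14 + (E)-3-iodoacrolein 18, whose E geometry (future C5=C6) comes from alkyne hydrozirconation.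
3. 14 ⇒ C10–Cl/C10=C11 (epoxy ketone + HCl) and C9=O (alcohol oxidation) ⇒ epoxy alcohol 9 ⇒ C14=C15 (Lindlar), C15–C16 (acetylide alkylation), C12–C13 (anti 1,2-propargylation) ⇒ (S)-4-silyloxycyclopentenone 1.
4. Rings: the only ring, the cyclopentenone, is taken intact from 1 and no ring is formed. The C12 carbinol centre is set in step 1 under control of the silyloxy-bearing carbon, which later becomes the C9 carbonyl.

Key step: step 14

Remark: positions are given in prostanoid numbering (C1 = ester carbon, C8–C12 = ring, C20 = terminal methyl). The (S)-enantiomer of 1 is assumed to be purchasable. The epoxide configuration drawn for 8–12 is the expected one and is erased in step 7.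

Step 1
Reactants: 1 (4S)-4-[(tert-butyldimethylsilyl)oxy]cyclopent-2-en-1-one; 2 3-bromoprop-1-yne
Product: 4 (1R,4S)-4-[(tert-butyldimethylsilyl)oxy]-1-(prop-2-yn-1-yl)cyclopent-2-en-1-ol, via allenylmagnesium bromide 3 (not isolated)
Conditions: 2, Mg, HgCl2 (cat.), Et2O, 0 °C; then 1, −78 °C; sat. aq NH4Cl
Reagents that add atoms: none
Why: Grignard propargylation: the allenyl Grignard adds 1,2 to the enone carbonyl (SE2′) to give the homopropargylic carbinol, attacking the face anti to the C4 silyloxy group, which sets the quaternary carbinol centre (future C12) with OH cis to OSi.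

Step 2
Reactants: 4 (1R,4S)-4-[(tert-butyldimethylsilyl)oxy]-1-(prop-2-yn-1-yl)cyclopent-2-en-1-ol; 5 1-iodopentane
Product: 7 (1R,4S)-4-[(tert-butyldimethylsilyl)oxy]-1-(oct-2-yn-1-yl)cyclopent-2-en-1-ol, via dilithium alkoxide-acetylide 6 (not isolated)
Conditions: n-BuLi (2.2 equiv), THF–DMPU, −78 → 0 °C; then 5, 0 → 23 °C; H2O
Reagents that add atoms: none
Why: Acetylide alkylation: the dianion is alkylated at the sp carbon by the primary iodide, the hindered tertiary alkoxide does not compete, and no stereocentre is touched.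

Step 3
Reactants: 7 (1R,4S)-4-[(tert-butyldimethylsilyl)oxy]-1-(oct-2-yn-1-yl)cyclopent-2-en-1-ol
Product: 8 4-[(tert-butyldimethylsilyl)oxy]-2-(oct-2-yn-1-yl)-6-oxabicyclo[3.1.0]hexan-2-ol (epoxide O, OH and OSi all cis; carbinol and silyloxy carbons as in 7)
Conditions: VO(acac)2 (cat.), t-BuOOH, CH2Cl2, 0 → 23 °C
Reagents that add atoms: tert-butyl hydroperoxide, CC(C)(C)OO
Why: Hydroxyl-directed vanadium-catalysed epoxidation: the tertiary allylic alkoxide delivers oxygen to the ring alkene on its own face while the alkyne is inert, and the two new epoxide centres are of no consequence because both carbons become sp2 in step 7.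

Step 4
Reactants: 8 4-[(tert-butyldimethylsilyl)oxy]-2-(oct-2-yn-1-yl)-6-oxabicyclo[3.1.0]hexan-2-ol
Product: 9 4-[(tert-butyldimethylsilyl)oxy]-2-[(2Z)-oct-2-en-1-yl]-6-oxabicyclo[3.1.0]hexan-2-ol (all-cis as in 8)
Conditions: H2 (1 atm), Pd/CaCO3–Pb (Lindlar catalyst), quinoline, EtOAc, 23 °C
Reagents that add atoms: none
Why: Lindlar semihydrogenation: syn delivery of H2 on the poisoned Pd surface should give the 14Z alkene, and the epoxide and silyl ether are not reduced.

Step 5
Reactants: 9 4-[(tert-butyldimethylsilyl)oxy]-2-[(2Z)-oct-2-en-1-yl]-6-oxabicyclo[3.1.0]hexan-2-ol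
Product: 10 2-[(2Z)-oct-2-en-1-yl]-6-oxabicyclo[3.1.0]hexane-2,4-diol (all-cis)
Conditions: TBAF, THF, 0 → 23 °C
Reagents that add atoms: none
Why: Fluoride desilylation frees the secondary alcohol; the cis relationship of both oxygens to the epoxide rules out intramolecular backside opening, so no stereocentre changes.

Step 6
Reactants: 10 2-[(2Z)-oct-2-en-1-yl]-6-oxabicyclo[3.1.0]hexane-2,4-diol
Product: 11 (1R,4R,5S)-4-hydroxy-4-[(2Z)-oct-2-en-1-yl]-6-oxabicyclo[3.1.0]hexan-2-one
Conditions: Dess–Martin periodinane, NaHCO3, CH2Cl2, 0 → 23 °C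
Reagents that add atoms: none
Why: Dess–Martin oxidation of the only oxidisable (secondary) alcohol places the carbonyl at C9 under non-basic conditions, so the β-hydroxy ketone cannot open by retro-aldol and the C12 centre is preserved.

Step 7
Reactants: 11 (1R,4R,5S)-4-hydroxy-4-[(2Z)-oct-2-en-1-yl]-6-oxabicyclo[3.1.0]hexan-2-one
Product: 13 (4R)-2-chloro-4-hydroxy-4-[(2Z)-oct-2-en-1-yl]cyclopent-2-en-1-one, via chlorohydrin 12 (not isolated)
Conditions: HCl (4 M in 1,4-dioxane), THF, 0 → 23 °C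
Reagents that add atoms: hydrogen chloride, Cl
Why: Acid-mediated epoxy-ketone opening and dehydration: chloride opens the protonated epoxide at the carbon α to the carbonyl (SN2 accelerated by C=O, the β-carbon being neopentyl-like) and the α-chloro-β-hydroxy ketone loses water by E1cB to the 2-chloroenone, leaving the quaternary carbinol untouched.

Step 8
Reactants: 13 (4R)-2-chloro-4-hydroxy-4-[(2Z)-oct-2-en-1-yl]cyclopent-2-en-1-one
Product: 14 (4R)-2-chloro-4-[(2Z)-oct-2-en-1-yl]-4-[(trimethylsilyl)oxy]cyclopent-2-en-1-one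
Conditions: N-(trimethylsilyl)imidazole, CH2Cl2, 23 °C
Reagents that add atoms: N-(trimethylsilyl)imidazole, C[Si](C)(C)n1ccnc1
Why: Silylation of the tertiary alcohol with a strong silyl donor under neutral conditions masks the β-hydroxyl so that the ketone can be enolised cleanly in step 11.

Step 9
Reactants: 15 3,3-diethoxyprop-1-yne
Product: 17 (1E)-3,3-diethoxy-1-iodoprop-1-ene, via alkenylzirconocene chloride 16 (not isolated)
Conditions: Cp2Zr(H)Cl, THF, 23 °C; then I2, 0 °C
Reagents that add atoms: iodine, II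
Why: Hydrozirconation–iodinolysis: syn addition of Zr–H places Zr on the terminal carbon and iodine replaces it with retention, fixing the E geometry of the future C5=C6 bond.

Step 10
Reactants: 17 (1E)-3,3-diethoxy-1-iodoprop-1-ene
Product: 18 (2E)-3-iodoprop-2-enal
Conditions: oxalic acid (cat.), H2O, SiO2, CH2Cl2, 23 °C; dried solution used at once
Reagents that add atoms: water, O
Why: Mild acid-catalysed acetal hydrolysis should release the aldehyde without isomerising the vinyl iodide.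

Step 11
Reactants: 14 (4R)-2-chloro-4-[(2Z)-oct-2-en-1-yl]-4-[(trimethylsilyl)oxy]cyclopent-2-en-1-one; 18 (2E)-3-iodoprop-2-enal
Product: 20 (4R)-2-chloro-5-[(2E)-1-hydroxy-3-iodoprop-2-en-1-yl]-4-[(2Z)-oct-2-en-1-yl]-4-[(trimethylsilyl)oxy]cyclopent-2-en-1-one (diastereomer mixture at C5 and the carbinol carbon), via lithium enolate 19 (not isolated)
Conditions: LDA, THF, −78 °C; then 18, −78 °C; AcOH
Reagents that add atoms: none
Why: Directed aldol addition: LDA removes a proton from the only enolisable position (ring CH2, C8) and the lithium enolate adds 1,2 to the aldehyde at −78 °C; the two new centres are not controlled and are removed in step 12.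

Step 12
Reactants: 20 (4R)-2-chloro-5-[(2E)-1-hydroxy-3-iodoprop-2-en-1-yl]-4-[(2Z)-oct-2-en-1-yl]-4-[(trimethylsilyl)oxy]cyclopent-2-en-1-one
Product: 22 (4S,5E)-2-chloro-5-[(2E)-3-iodoprop-2-en-1-ylidene]-4-[(2Z)-oct-2-en-1-yl]-4-[(trimethylsilyl)oxy]cyclopent-2-en-1-one, via mesylate 21 (not isolated)
Conditions: MsCl, Et3N, CH2Cl2, −20 → 23 °C
Reagents that add atoms: none
Why: Mesylation and E1cB elimination: the β-mesyloxy ketone eliminates through its enolate to the conjugated exocyclic alkene, expected mainly as the E isomer (chain anti to the carbonyl), and the vinyl iodide geometry is retained.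

Step 13
Reactants: 23 methyl 4-iodobutanoate
Product: 24 (4-methoxy-4-oxobutyl)zinc iodide (THF solution)
Conditions: Zn dust (activated with BrCH2CH2Br, TMSCl), THF, 40 °C
Reagents that add atoms: zinc, [Zn]
Why: Direct zinc insertion into a primary alkyl iodide gives the ester-bearing alkylzinc iodide, since the C–Zn bond does not attack the ester.

Step 14
Reactants: 22 (4S,5E)-2-chloro-5-[(2E)-3-iodoprop-2-en-1-ylidene]-4-[(2Z)-oct-2-en-1-yl]-4-[(trimethylsilyl)oxy]cyclopent-2-en-1-one; 24 (4-methoxy-4-oxobutyl)zinc iodide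
Product: 26 methyl (5E,7E)-7-[(5S)-3-chloro-5-hydroxy-5-[(2Z)-oct-2-en-1-yl]-2-oxocyclopent-3-en-1-ylidene]hept-5-enoate, via trimethylsilyl ether 25 (not isolated)
Conditions: 24 (1.5 equiv), Pd(dppf)Cl2 (5 mol %), THF, 23 °C; then 0.5 M aq HCl, THF, 0 °C
Reagents that add atoms: none
Why: Negishi cross-coupling: Pd(0) inserts into the C5–I bond of 22, the primary alkylzinc iodide 24 transmetalates, and reductive elimination forms the C4–C5 bond with retention of the 5E geometry. The closest known reaction type is the Pd-catalysed coupling of (E)-alkenyl iodides with ester-bearing alkylzinc iodides. No ring is closed and no stereocentre is formed; the C12 centre and the 7E and 14Z alkenes are only carried through. The step needs selectivity for C5–I over C10–Cl and over 1,4- or 1,6-addition to the cross-conjugated dienone: the iodide is a doubly vinylogous acyl iodide (C9=O conjugated through C8=C7 and C6=C5), so oxidative addition is fast at 23 °C, whereas the α-chloroenone C–Cl bond should be inert to Pd(dppf) at this temperature and alkylzinc iodides do not add to enones in THF without copper or a Lewis acid. The wide bite angle of dppf favours reductive elimination over β-hydride elimination of the alkyl–Pd intermediate. The dilute-acid work-up hydrolyses the tertiary trimethylsilyl ether 25 to the free carbinol without affecting the methyl ester or the dienone.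

**Compound list**
1 | (4S)-4-[(tert-butyldimethylsilyl)oxy]cyclopent-2-en-1-one | O=C1C=C[C@@H](O[Si](C)(C)C(C)(C)C)C1 | starting material
2 | 3-bromoprop-1-yne (propargyl bromide) | C#CCBr | starting material
3 | propa-1,2-dien-1-ylmagnesium bromide (allenylmagnesium bromide) | C=C=C[Mg]Br | intermediate
4 | (1R,4S)-4-[(tert-butyldimethylsilyl)oxy]-1-(prop-2-yn-1-yl)cyclopent-2-en-1-ol | C#CC[C@]1(O)C=C[C@@H](O[Si](C)(C)C(C)(C)C)C1 | intermediate
5 | 1-iodopentane | CCCCCI | starting material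
6 | dilithium alkoxide-acetylide of 4 | [Li]C#CC[C@]1(O[Li])C=C[C@@H](O[Si](C)(C)C(C)(C)C)C1 | intermediate
7 | (1R,4S)-4-[(tert-butyldimethylsilyl)oxy]-1-(oct-2-yn-1-yl)cyclopent-2-en-1-ol | CCCCCC#CC[C@]1(O)C=C[C@@H](O[Si](C)(C)C(C)(C)C)C1 | intermediate
8 | 4-[(tert-butyldimethylsilyl)oxy]-2-(oct-2-yn-1-yl)-6-oxabicyclo[3.1.0]hexan-2-ol, epoxide O, OH and OSi all cis | CCCCCC#CC[C@]1(O)[C@H]2O[C@H]2[C@@H](O[Si](C)(C)C(C)(C)C)C1 | intermediate
9 | 4-[(tert-butyldimethylsilyl)oxy]-2-[(2Z)-oct-2-en-1-yl]-6-oxabicyclo[3.1.0]hexan-2-ol, all-cis | CCCCC/C=C\C[C@]1(O)[C@H]2O[C@H]2[C@@H](O[Si](C)(C)C(C)(C)C)C1 | intermediate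
10 | 2-[(2Z)-oct-2-en-1-yl]-6-oxabicyclo[3.1.0]hexane-2,4-diol, all-cis | CCCCC/C=C\C[C@]1(O)[C@H]2O[C@H]2[C@@H](O)C1 | intermediate
11 | (1R,4R,5S)-4-hydroxy-4-[(2Z)-oct-2-en-1-yl]-6-oxabicyclo[3.1.0]hexan-2-one | CCCCC/C=C\C[C@]1(O)[C@H]2O[C@H]2C(=O)C1 | intermediate
12 | (2S,3R,4R)-2-chloro-3,4-dihydroxy-4-[(2Z)-oct-2-en-1-yl]cyclopentan-1-one | CCCCC/C=C\C[C@]1(O)[C@@H](O)[C@H](Cl)C(=O)C1 | intermediate
13 | (4R)-2-chloro-4-hydroxy-4-[(2Z)-oct-2-en-1-yl]cyclopent-2-en-1-one | CCCCC/C=C\C[C@]1(O)C=C(Cl)C(=O)C1 | intermediate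
14 | (4R)-2-chloro-4-[(2Z)-oct-2-en-1-yl]-4-[(trimethylsilyl)oxy]cyclopent-2-en-1-one | CCCCC/C=C\C[C@]1(O[Si](C)(C)C)C=C(Cl)C(=O)C1 | intermediate
15 | 3,3-diethoxyprop-1-yne | CCOC(OCC)C#C | starting material
16 | chlorobis(cyclopentadienyl)[(1E)-3,3-diethoxyprop-1-en-1-yl]zirconium | CCOC(OCC)/C=C/[Zr](Cl)(C1C=CC=C1)C1C=CC=C1 | intermediate
17 | (1E)-3,3-diethoxy-1-iodoprop-1-ene | CCOC(OCC)/C=C/I | intermediate
18 | (2E)-3-iodoprop-2-enal | O=C/C=C/I | intermediate
19 | lithium enolate of 14 (lithium 2-chloro-4-[(2Z)-oct-2-en-1-yl]-4-[(trimethylsilyl)oxy]cyclopenta-1,5-dien-1-olate) | CCCCC/C=C\C[C@]1(O[Si](C)(C)C)C=C(Cl)C(O[Li])=C1 | intermediate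
20 | (4R)-2-chloro-5-[(2E)-1-hydroxy-3-iodoprop-2-en-1-yl]-4-[(2Z)-oct-2-en-1-yl]-4-[(trimethylsilyl)oxy]cyclopent-2-en-1-one, diastereomer mixture at C5 and the carbinol carbon | CCCCC/C=C\C[C@]1(O[Si](C)(C)C)C=C(Cl)C(=O)C1C(O)/C=C/I | intermediate
21 | methanesulfonate of 20 | CCCCC/C=C\C[C@]1(O[Si](C)(C)C)C=C(Cl)C(=O)C1C(OS(C)(=O)=O)/C=C/I | intermediate
22 | (4S,5E)-2-chloro-5-[(2E)-3-iodoprop-2-en-1-ylidene]-4-[(2Z)-oct-2-en-1-yl]-4-[(trimethylsilyl)oxy]cyclopent-2-en-1-one | CCCCC/C=C\C[C@]1(O[Si](C)(C)C)C=C(Cl)C(=O)/C1=C/C=C/I | intermediate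
23 | methyl 4-iodobutanoate | COC(=O)CCCI | starting material
24 | (4-methoxy-4-oxobutyl)zinc iodide | COC(=O)CCC[Zn]I | intermediate
25 | methyl (5E,7E)-7-[(5S)-3-chloro-5-[(2Z)-oct-2-en-1-yl]-2-oxo-5-[(trimethylsilyl)oxy]cyclopent-3-en-1-ylidene]hept-5-enoate | CCCCC/C=C\C[C@]1(O[Si](C)(C)C)C=C(Cl)C(=O)/C1=C/C=C/CCCC(=O)OC | intermediate
26 | methyl (5E,7E)-7-[(5S)-3-chloro-5-hydroxy-5-[(2Z)-oct-2-en-1-yl]-2-oxocyclopent-3-en-1-ylidene]hept-5-enoate | CCCCC/C=C\C[C@]1(O)C=C(Cl)C(=O)/C1=C/C=C/CCCC(=O)OC | target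

**Step count**
Total: 14 steps. Longest linear sequence: 11 steps (steps 1–8, 11, 12, 14).

**Steps most likely to fail**

Step 14 (key step). The electron-poor iodotrienone may be consumed by conjugate addition of the alkylzinc or by decomposition before oxidative addition and transmetalation, or β-hydride elimination at palladium may reduce the C5–I bond. Fallback: the ester arm is joined to the three-carbon unit before the ring is attached. Setting out from 17 and 24 (and 14), Pd(dppf)Cl2-catalysed Negishi coupling of 24 with acetal 17 should give methyl (5E)-7,7-diethoxyhept-5-enoate F1. Aqueous oxalic acid should release methyl (5E)-7-oxohept-5-enoate F2. Addition of lithium enolate 19 (from 14, LDA, −78 °C) to F2 should give methyl (5E)-7-hydroxy-7-[(5R)-3-chloro-5-[(2Z)-oct-2-en-1-yl]-2-oxo-5-[(trimethylsilyl)oxy]cyclopent-3-en-1-yl]hept-5-enoate F3. MsCl/Et3N should dehydrate F3 to the trimethylsilyl ether 25, where the route is rejoined; the acidic work-up of step 14 then gives 26.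

Step 11. The lithium enolate may lose its β-silyloxy group (cyclopentadienone formation), or the β-iodoenal may undergo 1,4-addition with loss of iodide instead of 1,2-addition. Fallback: a Mukaiyama-type addition to the acetal avoids both the lithium enolate and the free aldehyde and replaces steps 11 and 12. Setting out from 14 and 17, soft enolisation of 14 (TMSOTf, Et3N, CH2Cl2, 0 °C) should give (5R)-2-chloro-5-[(2Z)-oct-2-en-1-yl]-3,5-bis[(trimethylsilyl)oxy]cyclopenta-1,3-diene F4. TMSOTf-catalysed addition of F4 to 17 (CH2Cl2, −78 °C) should give (4R)-2-chloro-5-[(2E)-1-ethoxy-3-iodoprop-2-en-1-yl]-4-[(2Z)-oct-2-en-1-yl]-4-[(trimethylsilyl)oxy]cyclopent-2-en-1-one F5. DBU should eliminate ethanol from F5 under equilibrating E1cB conditions to give 22, where the route is rejoined.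

Step 7. Acid may cause loss of the tertiary hydroxyl (dehydration towards C8), or the chlorohydrin may fail to dehydrate. Fallback: non-protic opening of the silylated epoxide followed by base-induced elimination, bypassing 13 and step 8. Setting out from 11, N-(trimethylsilyl)imidazole should give (1R,4R,5S)-4-[(2Z)-oct-2-en-1-yl]-4-[(trimethylsilyl)oxy]-6-oxabicyclo[3.1.0]hexan-2-one F6. TMSCl with catalytic Bu4NCl (CH2Cl2, 0 °C) should open the epoxide at the α-carbon to give (2S,3R,4R)-2-chloro-4-[(2Z)-oct-2-en-1-yl]-3,4-bis[(trimethylsilyl)oxy]cyclopentan-1-one F7. DBU should expel trimethylsilanolate from F7 (E1cB) to give 14, where the route is rejoined.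

**Further compounds**
F1 | step 14 | methyl (5E)-7,7-diethoxyhept-5-enoate | CCOC(OCC)/C=C/CCCC(=O)OC
F2 | step 14 | methyl (5E)-7-oxohept-5-enoate | O=C/C=C/CCCC(=O)OC
F3 | step 14 | methyl (5E)-7-hydroxy-7-[(5R)-3-chloro-5-[(2Z)-oct-2-en-1-yl]-2-oxo-5-[(trimethylsilyl)oxy]cyclopent-3-en-1-yl]hept-5-enoate | CCCCC/C=C\C[C@]1(O[Si](C)(C)C)C=C(Cl)C(=O)C1C(O)/C=C/CCCC(=O)OC
F4 | step 11 | (5R)-2-chloro-5-[(2Z)-oct-2-en-1-yl]-3,5-bis[(trimethylsilyl)oxy]cyclopenta-1,3-diene | CCCCC/C=C\C[C@]1(O[Si](C)(C)C)C=C(Cl)C(O[Si](C)(C)C)=C1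
F5 | step 11 | (4R)-2-chloro-5-[(2E)-1-ethoxy-3-iodoprop-2-en-1-yl]-4-[(2Z)-oct-2-en-1-yl]-4-[(trimethylsilyl)oxy]cyclopent-2-en-1-one | CCCCC/C=C\C[C@]1(O[Si](C)(C)C)C=C(Cl)C(=O)C1C(OCC)/C=C/I
F6 | step 7 | (1R,4R,5S)-4-[(2Z)-oct-2-en-1-yl]-4-[(trimethylsilyl)oxy]-6-oxabicyclo[3.1.0]hexan-2-one | CCCCC/C=C\C[C@]1(O[Si](C)(C)C)[C@H]2O[C@H]2C(=O)C1
F7 | step 7 | (2S,3R,4R)-2-chloro-4-[(2Z)-oct-2-en-1-yl]-3,4-bis[(trimethylsilyl)oxy]cyclopentan-1-one | CCCCC/C=C\C[C@]1(O[Si](C)(C)C)[C@@H](O[Si](C)(C)C)[C@H](Cl)C(=O)C1
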